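Ring B (C5–C6–C7–C8–C9–C10) is closed last, through the C9–C10 bond. A tertiary cation at C10, released from a ring A cyclohexanol, is captured by C9 of a (Z)-allylsilane whose CH2SiMe3 group sits on C8; loss of silicon leaves exactly the C8=C12 exocyclic methylidene that ring B carries next to C9. One operation therefore closes the ring, builds the quaternary C10, sets C9 and fixes the alkene position, all relayed from the single C5 stereocentre. The precursor is a monocyclic 1,3,3-trimethylcyclohexanol carrying the complete arylated side chain, made by carbocupration of a terminal alkyne. The arene is then taken to the epoxyquinone and acylated with a desymmetrised hydroxymethylglutarate.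

Key step: step 10

Remark: drimane numbering is used for the decalin (C8 carries the methylidene C12, C9 the C11 methylene link, C10 the angular methyl) and primed locants for the oxygenated six-membered ring; the oxirane is treated as an oxidation level of that ring, added after the carbon framework is complete, so ring B is the last carbocycle to close.

Step 1
Reactants: 1 2,4,4-trimethylcyclohex-2-en-1-one
Product: 2 (1S)-2,4,4-trimethylcyclohex-2-en-1-ol
Conditions: (R)-Me-CBS oxazaborolidine (10 mol%), BH3·SMe2, THF, −20 °C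
Reagents that add atoms: none
Why: Corey–Bakshi–Shibata reduction, in which the methyl-substituted alkene side of the enone acts as the large group and the CH2 side as the small one, so hydride is delivered to the face that gives the (S)-allylic alcohol.

Step 2
Reactants: 2 (1S)-2,4,4-trimethylcyclohex-2-en-1-ol
Product: 3 (1S)-2,4,4-trimethylcyclohex-2-en-1-yl pyridine-2-carboxylate
Conditions: picolinic acid, DCC, DMAP (cat.), CH2Cl2, 0 °C → rt
Reagents that add atoms: pyridine-2-carboxylic acid, OC(=O)c1ccccn1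
Why: Steglich esterification installs the chelating picolinate leaving group without touching the carbinol configuration.

Step 3
Reactants: 3 (1S)-2,4,4-trimethylcyclohex-2-en-1-yl pyridine-2-carboxylate; 4 (4-bromobut-1-yn-1-yl)trimethylsilane
Product: 6 trimethyl{4-[(1S)-2,6,6-trimethylcyclohex-2-en-1-yl]but-1-yn-1-yl}silane, via Grignard reagent 5 (not isolated)
Conditions: 4, Mg, THF; then CuBr·SMe2, 3, THF, −40 → 0 °C; aq. NH4Cl
Reagents that add atoms: none
Why: Copper-mediated anti-SN2' substitution of an allylic picolinate by a Grignard reagent, in which magnesium chelation by the picolinate directs the alkylcopper to the γ-carbon on the face opposite the leaving group, so the carbinol chirality is transferred to the new (S)-centre (C5 of the target) and the alkene moves to C1=C10.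

Step 4
Reactants: 6 trimethyl{4-[(1S)-2,6,6-trimethylcyclohex-2-en-1-yl]but-1-yn-1-yl}silane
Product: 8 (2S)-2-(but-3-yn-1-yl)-1,3,3-trimethylcyclohexan-1-ol (both C1 epimers), via silylalkyne alcohol 7 (not isolated)
Conditions: Co(acac)2 (cat.), PhSiH3, O2 (1 atm), THF, rt; then K2CO3, MeOH, rt
Reagents that add atoms: dioxygen, O=O
Why: Mukaiyama hydration (Markovnikov hydrogen-atom transfer, O2 capture of the tertiary radical, reduction of the peroxide) gives the tertiary alcohol, whose configuration is irrelevant because it is ionised later, and methanolic carbonate then cleaves the alkynyl C–Si bond; C5 is not involved.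

Step 5
Reactants: 9 4-bromo-2,5-dimethoxybenzaldehyde
Product: 10 4-bromo-2-hydroxy-5-methoxybenzaldehyde
Conditions: BCl3, CH2Cl2, −78 °C → rt; H2O
Reagents that add atoms: none
Why: Chelation-controlled demethylation, in which BCl3 bridges the aldehyde and the ortho methoxy oxygen and cleaves only that ether, differentiating the two oxygens of the future quinone.

Step 6
Reactants: 10 4-bromo-2-hydroxy-5-methoxybenzaldehyde
Product: 11 4-bromo-5-methoxy-2-{[tri(propan-2-yl)silyl]oxy}benzaldehyde
Conditions: TIPSCl, imidazole, DMF, rt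
Reagents that add atoms: chlorotri(propan-2-yl)silane, CC(C)[Si](Cl)(C(C)C)C(C)C
Why: Standard phenol silylation; the bulky aryl silyl ether should survive the organocopper, Lewis acid and organolithium steps.

Step 7
Reactants: 11 4-bromo-5-methoxy-2-{[tri(propan-2-yl)silyl]oxy}benzaldehyde
Product: 12 (4-bromo-5-methoxy-2-{[tri(propan-2-yl)silyl]oxy}phenyl)methanol
Conditions: DIBAL-H, CH2Cl2, −78 °C; Rochelle salt
Reagents that add atoms: none
Why: Hydride reduction of the aldehyde at low temperature, where the aluminium alkoxide should not trigger silyl migration from the phenol oxygen.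

Step 8
Reactants: 12 (4-bromo-5-methoxy-2-{[tri(propan-2-yl)silyl]oxy}phenyl)methanol
Product: 13 [5-bromo-2-(bromomethyl)-4-methoxyphenoxy]tri(propan-2-yl)silane
Conditions: CBr4, PPh3, CH2Cl2, 0 °C
Reagents that add atoms: tetrabromomethane, BrC(Br)(Br)Br
Why: Appel reaction converts the benzylic alcohol into the bromide under neutral conditions that the aryl silyl ether tolerates.

Step 9
Reactants: 8 (2S)-2-(but-3-yn-1-yl)-1,3,3-trimethylcyclohexan-1-ol; 13 [5-bromo-2-(bromomethyl)-4-methoxyphenoxy]tri(propan-2-yl)silane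
Product: 15 (2S)-2-[(3Z)-5-(4-bromo-5-methoxy-2-{[tri(propan-2-yl)silyl]oxy}phenyl)-3-[(trimethylsilyl)methyl]pent-3-en-1-yl]-1,3,3-trimethylcyclohexan-1-ol (both C1 epimers), via alkenylcopper magnesium alkoxide 14 (not isolated)
Conditions: Me3SiCH2MgCl (1.0 equiv), Et2O, −40 °C; then Me3SiCH2Cu·MgBrCl (from Me3SiCH2MgCl + CuBr·SMe2), Et2O/Me2S, −25 → 0 °C; then 13, DMPU, P(OEt)3, −20 °C → rt; aq. NH4Cl
Reagents that add atoms: (trimethylsilyl)methylmagnesium chloride, C[Si](C)(C)C[Mg]Cl
Why: Carbocupration, in which the silylmethylcopper reagent adds syn across the terminal alkyne with copper on the terminal carbon and the alkenylcopper is benzylated with retention, fixing the Z geometry (silylmethyl cis to the benzylic carbon); the aryl bromide is inert to organocopper.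

Step 10
Reactants: 15 (2S)-2-[(3Z)-5-(4-bromo-5-methoxy-2-{[tri(propan-2-yl)silyl]oxy}phenyl)-3-[(trimethylsilyl)methyl]pent-3-en-1-yl]-1,3,3-trimethylcyclohexan-1-ol
Product: 16 [5-bromo-4-methoxy-2-{[(1S,4aS,8aS)-5,5,8a-trimethyl-2-methylidenedecahydronaphthalen-1-yl]methyl}phenoxy]tri(propan-2-yl)silane
Conditions: TiCl4, 2,6-di-tert-butyl-4-methylpyridine, CH2Cl2, −78 → −40 °C; aq. NaHCO3
Reagents that add atoms: none
Why: TiCl4 ionises the tertiary alcohol (either C1 epimer, through its titanate or chloride) to the C10 cation while the hindered pyridine traps HCl; C9 of the allylsilane attacks this cation in an SE2' sense and the β-silyl cation at C8 loses Me3Si+ to leave the C8=C12 methylidene. The closest known reaction type is the allylsilane-terminated cation–olefin cyclisation (an intramolecular Hosomi–Sakurai alkylation of a tertiary cation). Ring B closes in a 6-endo-trig mode through a chair transition state with the C5 side chain equatorial on ring A. C10 is controlled by C5, since the new C9–C10 bond forms equatorially so that the methyl ends axial and the fusion trans, and C9 is controlled by the Z alkene geometry, which places C11 (trans to C7 on the alkene) equatorial. The step needs ring closure to outrun proton loss from the cation and protodesilylation; the β-silyl-enhanced nucleophile held in a six-membered transition state, the acid scavenger and the low temperature should secure this, and because no free Brønsted acid is present an alkene formed by elimination cannot re-enter and erode the C5 stereocentre. The alkene position is fixed by silicon, so no endocyclic isomer can form.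

Step 11
Reactants: 16 [5-bromo-4-methoxy-2-{[(1S,4aS,8aS)-5,5,8a-trimethyl-2-methylidenedecahydronaphthalen-1-yl]methyl}phenoxy]tri(propan-2-yl)silane
Product: 19 [2-methoxy-4-{[(1S,4aS,8aS)-5,5,8a-trimethyl-2-methylidenedecahydronaphthalen-1-yl]methyl}-5-{[tri(propan-2-yl)silyl]oxy}phenyl]methanol, via aryllithium 17 (not isolated), via aldehyde 18 (not isolated)
Conditions: t-BuLi (2.1 equiv), THF, −78 °C; DMF; then MeOH, NaBH4, 0 °C
Reagents that add atoms: N,N-dimethylformamide, CN(C)C=O
Why: Lithium–bromine exchange, formylation of the aryllithium and in situ borohydride reduction give the benzylic alcohol; the aryl silyl ether and the 1,1-disubstituted alkene are inert to these reagents.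

Step 12
Reactants: 19 [2-methoxy-4-{[(1S,4aS,8aS)-5,5,8a-trimethyl-2-methylidenedecahydronaphthalen-1-yl]methyl}-5-{[tri(propan-2-yl)silyl]oxy}phenyl]methanol
Product: 20 5-(hydroxymethyl)-4-methoxy-2-{[(1S,4aS,8aS)-5,5,8a-trimethyl-2-methylidenedecahydronaphthalen-1-yl]methyl}phenol
Conditions: TBAF, THF, 0 °C; aq. NH4Cl
Reagents that add atoms: none
Why: Fluoride cleaves the aryl Si–O bond and unmasks the phenol needed for dearomatisation.

Step 13
Reactants: 20 5-(hydroxymethyl)-4-methoxy-2-{[(1S,4aS,8aS)-5,5,8a-trimethyl-2-methylidenedecahydronaphthalen-1-yl]methyl}phenol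
Product: 21 5-(hydroxymethyl)-4,4-dimethoxy-2-{[(1S,4aS,8aS)-5,5,8a-trimethyl-2-methylidenedecahydronaphthalen-1-yl]methyl}cyclohexa-2,5-dien-1-one
Conditions: PhI(OAc)2, MeOH, 0 °C
Reagents that add atoms: methanol, CO
Why: Oxidative dearomatisation of a para-methoxyphenol, in which the phenolic carbon becomes the ketone and the methoxy-bearing carbon the dimethyl ketal, placing the enone carbonyl next to the terpenyl-substituted carbon.

Step 14
Reactants: 21 5-(hydroxymethyl)-4,4-dimethoxy-2-{[(1S,4aS,8aS)-5,5,8a-trimethyl-2-methylidenedecahydronaphthalen-1-yl]methyl}cyclohexa-2,5-dien-1-one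
Product: 22 (1R,6S)-4-(hydroxymethyl)-5,5-dimethoxy-1-{[(1S,4aS,8aS)-5,5,8a-trimethyl-2-methylidenedecahydronaphthalen-1-yl]methyl}-7-oxabicyclo[4.1.0]hept-3-en-2-one
Conditions: t-BuOOH, N-benzylcinchonidinium or N-benzylcinchoninium chloride (10 mol%; the pseudoenantiomer that gives the drawn configuration), aq. NaOH, toluene, 0 °C
Reagents that add atoms: tert-butyl hydroperoxide, CC(C)(C)OO
Why: Weitz–Scheffer nucleophilic epoxidation under chiral phase-transfer catalysis, in which the peroxide anion adds to the only unsubstituted β-carbon of the dienone (so only the terpenyl-substituted alkene reacts) and the face is chosen by the cinchona ion pair, as expected by analogy with other quinone monoketals, with the catalyst selected to give the (1R,6S)-epoxide.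

Step 15
Reactants: 23 dimethyl 3-hydroxy-3-methylpentanedioate
Product: 24 (3S)-3-hydroxy-5-methoxy-3-methyl-5-oxopentanoic acid
Conditions: pig liver esterase, phosphate buffer (pH 7), rt
Reagents that add atoms: water, O
Why: Enzymatic desymmetrisation, in which the esterase should hydrolyse the pro-R ester group of the prochiral diester to give the (S)-half-ester.

Step 16
Reactants: 24 (3S)-3-hydroxy-5-methoxy-3-methyl-5-oxopentanoic acid
Product: 25 1-methyl 5-(2-phenylpropan-2-yl) (3R)-3-hydroxy-3-methylpentanedioate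
Conditions: 2-phenylpropan-2-yl 2,2,2-trichloroacetimidate, CH2Cl2, rt
Reagents that add atoms: 2-phenylpropan-2-yl 2,2,2-trichloroacetimidate, CC(C)(OC(=N)C(Cl)(Cl)Cl)c1ccccc1
Why: Trichloroacetimidate esterification, in which the carboxylic acid itself protonates the imidate and is alkylated while the tertiary alcohol is untouched; the tertiary benzylic ester is base-stable but cleaved by dilute acid (the descriptor changes only through priorities).

Step 17
Reactants: 25 1-methyl 5-(2-phenylpropan-2-yl) (3R)-3-hydroxy-3-methylpentanedioate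
Product: 26 (3R)-3-hydroxy-3-methyl-5-oxo-5-[(2-phenylpropan-2-yl)oxy]pentanoic acid
Conditions: LiOH, THF/H2O, 0 °C; then cold dilute HCl to pH 4
Reagents that add atoms: lithium hydroxide, [Li+].[OH-]
Why: Saponification of the unhindered methyl ester with the hindered tertiary ester left intact; the stereocentre bears no hydrogen and cannot epimerise.

Step 18
Reactants: 22 (1R,6S)-4-(hydroxymethyl)-5,5-dimethoxy-1-{[(1S,4aS,8aS)-5,5,8a-trimethyl-2-methylidenedecahydronaphthalen-1-yl]methyl}-7-oxabicyclo[4.1.0]hept-3-en-2-one; 26 (3R)-3-hydroxy-3-methyl-5-oxo-5-[(2-phenylpropan-2-yl)oxy]pentanoic acid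
Product: 27 1-{[(1S,6R)-2,2-dimethoxy-5-oxo-6-{[(1S,4aS,8aS)-5,5,8a-trimethyl-2-methylidenedecahydronaphthalen-1-yl]methyl}-7-oxabicyclo[4.1.0]hept-3-en-3-yl]methyl} 5-(2-phenylpropan-2-yl) (3R)-3-hydroxy-3-methylpentanedioate
Conditions: EDC·HCl, DMAP (cat.), CH2Cl2, 0 °C → rt
Reagents that add atoms: none
Why: Steglich esterification of the primary allylic alcohol with the half-acid; the tertiary hydroxyl of the acid is too hindered to compete.

Step 19
Reactants: 27 1-{[(1S,6R)-2,2-dimethoxy-5-oxo-6-{[(1S,4aS,8aS)-5,5,8a-trimethyl-2-methylidenedecahydronaphthalen-1-yl]methyl}-7-oxabicyclo[4.1.0]hept-3-en-3-yl]methyl} 5-(2-phenylpropan-2-yl) (3R)-3-hydroxy-3-methylpentanedioate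
Product: 28 4'-oxomacrophorin D, (3S)-3-hydroxy-3-methyl-5-oxo-5-{[(1S,6R)-2,5-dioxo-6-{[(1S,4aS,8aS)-5,5,8a-trimethyl-2-methylidenedecahydronaphthalen-1-yl]methyl}-7-oxabicyclo[4.1.0]hept-3-en-3-yl]methoxy}pentanoic acid
Conditions: TFA (2 vol%), H2O, CH2Cl2, 0 °C
Reagents that add atoms: water, O
Why: Dilute aqueous acid hydrolyses the dimethyl ketal to the enedione and ionises the 2-phenylpropan-2-yl ester to the free acid (SN1 ester cleavage), under conditions expected to be too mild to protonate the 1,1-disubstituted alkene or open the electron-poor epoxide.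

Compound list
1 | 2,4,4-trimethylcyclohex-2-en-1-one | CC1=CC(C)(C)CCC1=O | starting material
2 | (1S)-2,4,4-trimethylcyclohex-2-en-1-ol | CC1=CC(C)(C)CC[C@@H]1O | intermediate
3 | (1S)-2,4,4-trimethylcyclohex-2-en-1-yl pyridine-2-carboxylate | CC1=CC(C)(C)CC[C@@H]1OC(=O)c1ccccn1 | intermediate
4 | (4-bromobut-1-yn-1-yl)trimethylsilane | C[Si](C)(C)C#CCCBr | starting material
5 | [4-(trimethylsilyl)but-3-yn-1-yl]magnesium bromide | C[Si](C)(C)C#CCC[Mg]Br | intermediate
6 | trimethyl{4-[(1S)-2,6,6-trimethylcyclohex-2-en-1-yl]but-1-yn-1-yl}silane | CC1=CCCC(C)(C)[C@@H]1CCC#C[Si](C)(C)C | intermediate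
7 | (2S)-1,3,3-trimethyl-2-[4-(trimethylsilyl)but-3-yn-1-yl]cyclohexan-1-ol (both C1 epimers) | CC1(O)CCCC(C)(C)[C@@H]1CCC#C[Si](C)(C)C | intermediate
8 | (2S)-2-(but-3-yn-1-yl)-1,3,3-trimethylcyclohexan-1-ol (both C1 epimers) | CC1(O)CCCC(C)(C)[C@@H]1CCC#C | intermediate
9 | 4-bromo-2,5-dimethoxybenzaldehyde | COc1cc(C=O)c(OC)cc1Br | starting material
10 | 4-bromo-2-hydroxy-5-methoxybenzaldehyde | COc1cc(C=O)c(O)cc1Br | intermediate
11 | 4-bromo-5-methoxy-2-{[tri(propan-2-yl)silyl]oxy}benzaldehyde | COc1cc(C=O)c(O[Si](C(C)C)(C(C)C)C(C)C)cc1Br | intermediate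
12 | (4-bromo-5-methoxy-2-{[tri(propan-2-yl)silyl]oxy}phenyl)methanol | COc1cc(CO)c(O[Si](C(C)C)(C(C)C)C(C)C)cc1Br | intermediate
13 | [5-bromo-2-(bromomethyl)-4-methoxyphenoxy]tri(propan-2-yl)silane | COc1cc(CBr)c(O[Si](C(C)C)(C(C)C)C(C)C)cc1Br | intermediate
14 | chloromagnesium (2S)-2-{(3Z)-4-cuprio-3-[(trimethylsilyl)methyl]but-3-en-1-yl}-1,3,3-trimethylcyclohexan-1-olate | CC1(O[Mg]Cl)CCCC(C)(C)[C@@H]1CC/C(C[Si](C)(C)C)=C/[Cu] | intermediate
15 | (2S)-2-[(3Z)-5-(4-bromo-5-methoxy-2-{[tri(propan-2-yl)silyl]oxy}phenyl)-3-[(trimethylsilyl)methyl]pent-3-en-1-yl]-1,3,3-trimethylcyclohexan-1-ol (both C1 epimers) | CC1(O)CCCC(C)(C)[C@@H]1CC/C(C[Si](C)(C)C)=C/Cc1cc(OC)c(Br)cc1O[Si](C(C)C)(C(C)C)C(C)C | intermediate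
16 | [5-bromo-4-methoxy-2-{[(1S,4aS,8aS)-5,5,8a-trimethyl-2-methylidenedecahydronaphthalen-1-yl]methyl}phenoxy]tri(propan-2-yl)silane | C=C1CC[C@H]2C(C)(C)CCC[C@]2(C)[C@H]1Cc1cc(OC)c(Br)cc1O[Si](C(C)C)(C(C)C)C(C)C | intermediate
17 | [2-methoxy-4-{[(1S,4aS,8aS)-5,5,8a-trimethyl-2-methylidenedecahydronaphthalen-1-yl]methyl}-5-{[tri(propan-2-yl)silyl]oxy}phenyl]lithium | C=C1CC[C@H]2C(C)(C)CCC[C@]2(C)[C@H]1Cc1cc(OC)c([Li])cc1O[Si](C(C)C)(C(C)C)C(C)C | intermediate
18 | 2-methoxy-4-{[(1S,4aS,8aS)-5,5,8a-trimethyl-2-methylidenedecahydronaphthalen-1-yl]methyl}-5-{[tri(propan-2-yl)silyl]oxy}benzaldehyde | C=C1CC[C@H]2C(C)(C)CCC[C@]2(C)[C@H]1Cc1cc(OC)c(C=O)cc1O[Si](C(C)C)(C(C)C)C(C)C | intermediate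
19 | [2-methoxy-4-{[(1S,4aS,8aS)-5,5,8a-trimethyl-2-methylidenedecahydronaphthalen-1-yl]methyl}-5-{[tri(propan-2-yl)silyl]oxy}phenyl]methanol | C=C1CC[C@H]2C(C)(C)CCC[C@]2(C)[C@H]1Cc1cc(OC)c(CO)cc1O[Si](C(C)C)(C(C)C)C(C)C | intermediate
20 | 5-(hydroxymethyl)-4-methoxy-2-{[(1S,4aS,8aS)-5,5,8a-trimethyl-2-methylidenedecahydronaphthalen-1-yl]methyl}phenol | C=C1CC[C@H]2C(C)(C)CCC[C@]2(C)[C@H]1Cc1cc(OC)c(CO)cc1O | intermediate
21 | 5-(hydroxymethyl)-4,4-dimethoxy-2-{[(1S,4aS,8aS)-5,5,8a-trimethyl-2-methylidenedecahydronaphthalen-1-yl]methyl}cyclohexa-2,5-dien-1-one | C=C1CC[C@H]2C(C)(C)CCC[C@]2(C)[C@H]1CC1=CC(OC)(OC)C(CO)=CC1=O | intermediate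
22 | (1R,6S)-4-(hydroxymethyl)-5,5-dimethoxy-1-{[(1S,4aS,8aS)-5,5,8a-trimethyl-2-methylidenedecahydronaphthalen-1-yl]methyl}-7-oxabicyclo[4.1.0]hept-3-en-2-one | C=C1CC[C@H]2C(C)(C)CCC[C@]2(C)[C@H]1C[C@@]12O[C@@H]1C(OC)(OC)C(CO)=CC2=O | intermediate
23 | dimethyl 3-hydroxy-3-methylpentanedioate | COC(=O)CC(C)(O)CC(=O)OC | starting material
24 | (3S)-3-hydroxy-5-methoxy-3-methyl-5-oxopentanoic acid | COC(=O)C[C@@](C)(O)CC(=O)O | intermediate
25 | 1-methyl 5-(2-phenylpropan-2-yl) (3R)-3-hydroxy-3-methylpentanedioate | COC(=O)C[C@@](C)(O)CC(=O)OC(C)(C)c1ccccc1 | intermediate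
26 | (3R)-3-hydroxy-3-methyl-5-oxo-5-[(2-phenylpropan-2-yl)oxy]pentanoic acid | OC(=O)C[C@@](C)(O)CC(=O)OC(C)(C)c1ccccc1 | intermediate
27 | 1-{[(1S,6R)-2,2-dimethoxy-5-oxo-6-{[(1S,4aS,8aS)-5,5,8a-trimethyl-2-methylidenedecahydronaphthalen-1-yl]methyl}-7-oxabicyclo[4.1.0]hept-3-en-3-yl]methyl} 5-(2-phenylpropan-2-yl) (3R)-3-hydroxy-3-methylpentanedioate | C=C1CC[C@H]2C(C)(C)CCC[C@]2(C)[C@H]1C[C@@]12O[C@@H]1C(OC)(OC)C(COC(=O)C[C@@](C)(O)CC(=O)OC(C)(C)c3ccccc3)=CC2=O | intermediate
28 | 4'-oxomacrophorin D | C=C1CC[C@H]2C(C)(C)CCC[C@]2(C)[C@H]1C[C@@]12O[C@@H]1C(=O)C(COC(=O)C[C@@](C)(O)CC(=O)O)=CC2=O | target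

Total step count: 19. Longest linear sequence: 12 steps (steps 1–4, 9–14, 18, 19).

Steps most likely to fail

1. Step 10 (key step). Loss of a proton from the C10 cation, or protodesilylation of the allylsilane by acid released on ionisation of the free alcohol, may outrun ring closure. The fallback generates the same cation without any proton source and sets out from 6. Markovnikov hydrofluorination of 6 (Fe2(C2O4)3·6H2O, NaBH4, Selectfluor, MeCN/H2O, 0 °C) should give {4-[(1S)-2-fluoro-2,6,6-trimethylcyclohexyl]but-1-yn-1-yl}trimethylsilane F1. K2CO3 in MeOH then gives (1S)-1-(but-3-yn-1-yl)-2-fluoro-2,6,6-trimethylcyclohexane F2. The carbocupration and benzylation of step 9 with 13 then give [5-bromo-2-{(2Z)-5-[(1S)-2-fluoro-2,6,6-trimethylcyclohexyl]-3-[(trimethylsilyl)methyl]pent-2-en-1-yl}-4-methoxyphenoxy]tri(propan-2-yl)silane F3. Catalytic BF3·OEt2 in CH2Cl2 at −78 °C abstracts fluoride from the tertiary C–F bond, a known allylation of tertiary alkyl fluorides by allylsilanes driven by Si–F bond formation, and ring closure comes back to the route at 16.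

2. Step 9. The weakly nucleophilic silylmethylcopper may add too slowly to the alkyne, or the alkenylcopper may be protonated before it is benzylated. The fallback sets out from 8 and splits the three-component coupling into two catalytic steps. Copper-catalysed borylative alkylation of the alkyne (CuCl, Xantphos, B2pin2, NaOt-Bu, ICH2SiMe3, THF) adds boron to the terminal carbon and the silylmethyl group syn to the internal carbon. This gives (2S)-1,3,3-trimethyl-2-{(3Z)-4-(4,4,5,5-tetramethyl-1,3,2-dioxaborolan-2-yl)-3-[(trimethylsilyl)methyl]but-3-en-1-yl}cyclohexan-1-ol F4. Suzuki–Miyaura coupling of F4 with the benzylic bromide 13 (Pd(PPh3)4, K3PO4, THF/H2O), which proceeds with retention at the alkene, comes back to the route at 15.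

3. Step 14. Facial selectivity of peroxide attack under ion-pair control may be poor, because the bulky α-substituent differs from the substrates on which the analogy rests. The fallback sets out from 21 and gives up reagent control. An uncatalysed Weitz–Scheffer epoxidation (t-BuOOH, DBU, CH2Cl2, 0 °C) gives both epoxides, which are diastereomers because the decalin is enantiopure and can be separated by chromatography. The unwanted one is (1S,6R)-4-(hydroxymethyl)-5,5-dimethoxy-1-{[(1S,4aS,8aS)-5,5,8a-trimethyl-2-methylidenedecahydronaphthalen-1-yl]methyl}-7-oxabicyclo[4.1.0]hept-3-en-2-one F5; the wanted one is 22, where the route is rejoined.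

Further compounds
F1 | step 10 | {4-[(1S)-2-fluoro-2,6,6-trimethylcyclohexyl]but-1-yn-1-yl}trimethylsilane | CC1(F)CCCC(C)(C)[C@@H]1CCC#C[Si](C)(C)C
F2 | step 10 | (1S)-1-(but-3-yn-1-yl)-2-fluoro-2,6,6-trimethylcyclohexane | CC1(F)CCCC(C)(C)[C@@H]1CCC#C
F3 | step 10 | [5-bromo-2-{(2Z)-5-[(1S)-2-fluoro-2,6,6-trimethylcyclohexyl]-3-[(trimethylsilyl)methyl]pent-2-en-1-yl}-4-methoxyphenoxy]tri(propan-2-yl)silane | CC1(F)CCCC(C)(C)[C@@H]1CC/C(C[Si](C)(C)C)=C/Cc1cc(OC)c(Br)cc1O[Si](C(C)C)(C(C)C)C(C)C
F4 | step 9 | (2S)-1,3,3-trimethyl-2-{(3Z)-4-(4,4,5,5-tetramethyl-1,3,2-dioxaborolan-2-yl)-3-[(trimethylsilyl)methyl]but-3-en-1-yl}cyclohexan-1-ol | CC1(O)CCCC(C)(C)[C@@H]1CC/C(C[Si](C)(C)C)=C/B1OC(C)(C)C(C)(C)O1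
F5 | step 14 | (1S,6R)-4-(hydroxymethyl)-5,5-dimethoxy-1-{[(1S,4aS,8aS)-5,5,8a-trimethyl-2-methylidenedecahydronaphthalen-1-yl]methyl}-7-oxabicyclo[4.1.0]hept-3-en-2-one | C=C1CC[C@H]2C(C)(C)CCC[C@]2(C)[C@H]1C[C@]12O[C@H]1C(OC)(OC)C(CO)=CC2=O
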